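**Plan**

- Retrosynthesis: the ArCH2–CH2Ar bridge is cut first (two identical aryl bromides plus a two-carbon linchpin). In each cyclopentane (C1 = benzylic quaternary carbon, C2 = CMe2, C3–C5 = the CH2 carbons) the bonds C2–C3 and C4–C5 are cut next, then the C1–C2 bond between the two fully substituted carbons, then the aryl–alkyne bond.
- Enabling feature: ring carbon C1 is flanked by C2, which can be a tertiary radical released from a carboxylic acid, and by C5, which can be a formyl carbon. C3–C4 can therefore be inserted as a vinylphosphonium unit that accepts the radical at C3 and, as an ylide at C4, olefinates C5 (formal [3+2] closure of the five-membered ring).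
- Forward order: arene, propargylic alcohol, E-allylic isobutyrate, Ireland–Claisen rearrangement (C1–C2, still acyclic), ozonolysis, annulation to the cyclopentene, twofold Suzuki coupling (bridge), hydrogenation, demethylation.
- Stereochemistry: the only stereocentre of each half (C1) comes from (R)-but-3-yn-2-ol by 1,3-chirality transfer in the chair Ireland–Claisen step and is never trigonal afterwards. Joining two identical (S) halves gives the C2-symmetric (S,S) target.

Key step: step 9

Remark: compound 14 is drawn as the open oxo acid; it is expected to rest largely as its ring-closed hydroxy lactone, which the carbonate base of step 9 opens to the carboxylate–aldehyde.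
Remark: compounds 1, 4, 15 and 18 are taken as commercial.

Step 1
Reactants: 1 4-bromo-2-methoxyphenol
Product: 2 4-bromo-2-iodo-6-methoxyphenol
Conditions: I2 (1.05 equiv), NaHCO3 (1.5 equiv), THF/H2O, 0 °C to rt
Reagents that add atoms: iodine, II
Why: Electrophilic aromatic iodination of the phenol(ate), whose para position carries bromine and whose other ortho position carries the methoxy group, so iodine should enter only at C-6.

Step 2
Reactants: 2 4-bromo-2-iodo-6-methoxyphenol
Product: 3 5-bromo-1-iodo-2,3-dimethoxybenzene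
Conditions: MeI (1.5 equiv), K2CO3 (2 equiv), DMF, rt
Reagents that add atoms: iodomethane, CI
Why: Williamson ether synthesis on the phenoxide, which gives the dimethyl-protected catechol that tolerates base, hydride, ozone, light and palladium in the later steps.

Step 3
Reactants: 3 5-bromo-1-iodo-2,3-dimethoxybenzene, 4 (R)-but-3-yn-2-ol
Product: 5 (2R)-4-(5-bromo-2,3-dimethoxyphenyl)but-3-yn-2-ol
Conditions: PdCl2(PPh3)2 (2 mol%), CuI (4 mol%), Et3N, THF, rt
Reagents that add atoms: none
Why: Sonogashira coupling, in which zerovalent palladium inserts into the C–I bond far faster than into the C–Br bond at room temperature and the carbinol stereocentre of 4 is not touched.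

Step 4
Reactants: 5 (2R)-4-(5-bromo-2,3-dimethoxyphenyl)but-3-yn-2-ol
Product: 7 (2R,3Z)-4-(5-bromo-2,3-dimethoxyphenyl)-4-iodobut-3-en-2-ol, via cyclic sodium alkenylaluminate 6 (not isolated)
Conditions: NaAlH2(OCH2CH2OMe)2 (Red-Al, 1.6 equiv), THF, 0 °C to rt; then I2, −78 to 0 °C
Reagents that add atoms: iodine, II
Why: Hydroxyl-directed trans-hydroalumination of the propargylic alcohol (hydride to the carbon next to the carbinol, aluminium on the aryl-bearing carbon in a five-membered oxaaluminacycle) followed by iodinolysis of the C–Al bond with retention, which should fix the Z iodoalkene and leave the carbinol centre untouched.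

Step 5
Reactants: 7 (2R,3Z)-4-(5-bromo-2,3-dimethoxyphenyl)-4-iodobut-3-en-2-ol
Product: 8 (2R,3E)-4-(5-bromo-2,3-dimethoxyphenyl)pent-3-en-2-ol
Conditions: MeZnCl (3 equiv), Pd(PPh3)4 (5 mol%), THF, rt
Reagents that add atoms: methylzinc chloride, C[Zn]Cl
Why: Negishi coupling of the alkenyl iodide with retention of geometry (methyl takes the place of iodine, giving the E trisubstituted alkene), while the electron-rich aryl bromide should be much slower in oxidative addition at room temperature.

Step 6
Reactants: 8 (2R,3E)-4-(5-bromo-2,3-dimethoxyphenyl)pent-3-en-2-ol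
Product: 9 (2R,3E)-4-(5-bromo-2,3-dimethoxyphenyl)pent-3-en-2-yl 2-methylpropanoate
Conditions: Me2CHCOCl (1.3 equiv), Et3N, DMAP (cat.), CH2Cl2, 0 °C
Reagents that add atoms: 2-methylpropanoyl chloride, CC(C)C(Cl)=O
Why: DMAP-catalysed O-acylation under basic conditions, which avoids ionisation of the acid-sensitive aryl-substituted allylic alcohol and keeps the C–O stereocentre.

Step 7
Reactants: 9 (2R,3E)-4-(5-bromo-2,3-dimethoxyphenyl)pent-3-en-2-yl 2-methylpropanoate
Product: 12 (3R,4E)-3-(5-bromo-2,3-dimethoxyphenyl)-2,2,3-trimethylhex-4-enoic acid, via silyl ketene acetal 10 (not isolated), via trimethylsilyl ester 11 (not isolated)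
Conditions: LiN(iPr)2 (1.3 equiv), Me3SiCl (1.5 equiv), THF, −78 °C, then warm to 65 °C; then 1 M HCl
Reagents that add atoms: none
Why: Ireland–Claisen rearrangement, in which the [3,3] shift through a chair transition state with the carbinol methyl pseudo-equatorial delivers the CMe2 carbon to the alkene face from which the C–O bond leaves, so the (R) carbinol centre should be transferred into the quaternary benzylic carbon with the spatial arrangement of the (S) centre of the target while the bond between the two quaternary carbons is made.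

Step 8
Reactants: 12 (3R,4E)-3-(5-bromo-2,3-dimethoxyphenyl)-2,2,3-trimethylhex-4-enoic acid
Product: 14 (3R)-3-(5-bromo-2,3-dimethoxyphenyl)-2,2,3-trimethyl-4-oxobutanoic acid, via secondary ozonide 13 (not isolated)
Conditions: O3, CH2Cl2, −78 °C (Sudan red 7B as end-point indicator); then Me2S, −78 °C to rt
Reagents that add atoms: ozone, [O-][O+]=O
Why: Ozonolysis with reductive work-up (Criegee mechanism), in which the disubstituted alkene should react far faster than the bromo-dimethoxyarene at −78 °C and the quaternary centre, having no hydrogen, cannot epimerise.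

Step 9
Reactants: 14 (3R)-3-(5-bromo-2,3-dimethoxyphenyl)-2,2,3-trimethyl-4-oxobutanoic acid, 15 vinyltriphenylphosphonium bromide
Product: 17 5-bromo-1,2-dimethoxy-3-[(1S)-1,5,5-trimethylcyclopent-2-en-1-yl]benzene, via phosphonium ylide 16 (not isolated)
Conditions: 15 (3 equiv), [Ir(dF(CF3)ppy)2(dtbbpy)]PF6 (2 mol%), Cs2CO3 (1.2 equiv), degassed DMSO (0.2 M in 14), blue LEDs (450 nm), rt
Reagents that add atoms: none
Why: Proposed new method: the caesium carboxylate of 14 is oxidised by the photoexcited trivalent iridium complex, loses CO2 and gives the tertiary radical at the CMe2 carbon, which adds to the CH2 terminus of 15 (first new bond); the α-phosphonio radical is then reduced by the divalent iridium complex to ylide 16, which olefinates the neighbouring aldehyde in an intramolecular Wittig reaction (second new bond, as the ring C=C) with loss of Ph3PO. The closest known reaction type is the light-driven three-component olefination of carboxylic acids, vinylphosphonium salts and aldehydes, together with the polar vinylphosphonium annulation of carbanions that carry a carbonyl group; here acid and aldehyde sit in one molecule, so the sequence becomes a formal [3+2] annulation. The five-membered ring closes by addition of the ylide carbon to the formyl carbon (5-exo-trig) through a fused oxaphosphetane, helped by the gem-dimethyl and quaternary substituents. No new stereocentre arises (the CMe2 carbon is not stereogenic), and the existing quaternary benzylic centre has no hydrogen and is never trigonal, so its configuration is kept. The step needs the intermolecular radical addition to outrun 1,2-formyl and 1,2-aryl shifts of the β-formyl β-aryl radical, which the nucleophilic tertiary radical and the cationic, strongly electrophilic acceptor used in excess at high concentration should secure; the ring can only contain the cis alkene.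

Step 10
Reactants: 17 5-bromo-1,2-dimethoxy-3-[(1S)-1,5,5-trimethylcyclopent-2-en-1-yl]benzene (2 equiv), 18 (E)-1,2-bis(4,4,5,5-tetramethyl-1,3,2-dioxaborolan-2-yl)ethene
Product: 20 (E)-1,2-bis{3,4-dimethoxy-5-[(1S)-1,5,5-trimethylcyclopent-2-en-1-yl]phenyl}ethene, via mono-coupled alkenylboronate 19 (not isolated)
Conditions: 18 (0.5 equiv), Pd(dppf)Cl2 (5 mol%), K3PO4 (3 M aq), 1,4-dioxane, 90 °C
Reagents that add atoms: none
Why: Twofold Suzuki–Miyaura coupling of the unhindered aryl bromide with the 1,2-diborylethene linchpin with retention of the E geometry, in which the hindered ring alkenes should not take part and the stereocentres are remote.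

Step 11
Reactants: 20 (E)-1,2-bis{3,4-dimethoxy-5-[(1S)-1,5,5-trimethylcyclopent-2-en-1-yl]phenyl}ethene
Product: 21 1,2-bis{3,4-dimethoxy-5-[(1S)-1,2,2-trimethylcyclopentyl]phenyl}ethane
Conditions: H2 (4 bar), 10% Pd/C, EtOAc/EtOH, rt
Reagents that add atoms: none
Why: Heterogeneous catalytic hydrogenation of the stilbene and of the two cis-disubstituted ring alkenes, which forms no stereocentre and does not touch the quaternary centres.

Step 12
Reactants: 21 1,2-bis{3,4-dimethoxy-5-[(1S)-1,2,2-trimethylcyclopentyl]phenyl}ethane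
Product: 23 5,5'-(ethane-1,2-diyl)bis{3-[(1S)-1,2,2-trimethylcyclopentyl]benzene-1,2-diol}, via cyclic bis(catechol bromoboronate) 22 (not isolated)
Conditions: BBr3 (6 equiv), CH2Cl2, −78 °C to rt; then H2O
Reagents that add atoms: none
Why: Lewis-acid cleavage of the four aryl methyl ethers by BBr3 (bromide attack on the O-methyl of the boron-complexed ether) through the cyclic catechol bromoboronates, which are hydrolysed on work-up while C–C bonds and the quaternary centres stay inert.

**Compound list**

1 | 4-bromo-2-methoxyphenol | COc1cc(Br)ccc1O | starting material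
2 | 4-bromo-2-iodo-6-methoxyphenol | COc1cc(Br)cc(I)c1O | intermediate
3 | 5-bromo-1-iodo-2,3-dimethoxybenzene | COc1cc(Br)cc(I)c1OC | intermediate
4 | (R)-but-3-yn-2-ol | C[C@@H](O)C#C | starting material
5 | (2R)-4-(5-bromo-2,3-dimethoxyphenyl)but-3-yn-2-ol | C[C@@H](O)C#Cc1cc(Br)cc(OC)c1OC | intermediate
6 | cyclic sodium alkenylaluminate: five-membered oxaaluminacycle (O and the aryl-bearing alkene carbon on aluminium, two 2-methoxyethoxy ligands), not isolated | [Na+].C[C@H]1O[Al-](OCCOC)(OCCOC)C(c2cc(Br)cc(OC)c2OC)=C1 | intermediate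
7 | (2R,3Z)-4-(5-bromo-2,3-dimethoxyphenyl)-4-iodobut-3-en-2-ol | C[C@@H](O)/C=C(\I)c1cc(Br)cc(OC)c1OC | intermediate
8 | (2R,3E)-4-(5-bromo-2,3-dimethoxyphenyl)pent-3-en-2-ol | C[C@@H](O)/C=C(\C)c1cc(Br)cc(OC)c1OC | intermediate
9 | (2R,3E)-4-(5-bromo-2,3-dimethoxyphenyl)pent-3-en-2-yl 2-methylpropanoate | CC(C)C(=O)O[C@H](C)/C=C(\C)c1cc(Br)cc(OC)c1OC | intermediate
10 | trimethylsilyl ketene acetal of ester 9, not isolated | CC(C)=C(O[Si](C)(C)C)O[C@H](C)/C=C(\C)c1cc(Br)cc(OC)c1OC | intermediate
11 | trimethylsilyl (3R,4E)-3-(5-bromo-2,3-dimethoxyphenyl)-2,2,3-trimethylhex-4-enoate, not isolated | C[Si](C)(C)OC(=O)C(C)(C)[C@@](C)(c1cc(Br)cc(OC)c1OC)/C=C/C | intermediate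
12 | (3R,4E)-3-(5-bromo-2,3-dimethoxyphenyl)-2,2,3-trimethylhex-4-enoic acid | OC(=O)C(C)(C)[C@@](C)(c1cc(Br)cc(OC)c1OC)/C=C/C | intermediate
13 | secondary ozonide (1,2,4-trioxolane) of 12, mixture at the two ozonide carbons, not isolated | OC(=O)C(C)(C)[C@@](C)(c1cc(Br)cc(OC)c1OC)C1OOC(C)O1 | intermediate
14 | (3R)-3-(5-bromo-2,3-dimethoxyphenyl)-2,2,3-trimethyl-4-oxobutanoic acid (open form of the hydroxy lactone) | OC(=O)C(C)(C)[C@@](C)(c1cc(Br)cc(OC)c1OC)C=O | intermediate
15 | vinyltriphenylphosphonium bromide | C=C[P+](c1ccccc1)(c1ccccc1)c1ccccc1.[Br-] | starting material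
16 | (2S)-2-(5-bromo-2,3-dimethoxyphenyl)-2,3,3-trimethyl-5-(triphenylphosphoranylidene)pentanal, not isolated | O=C[C@](C)(c1cc(Br)cc(OC)c1OC)C(C)(C)CC=P(c1ccccc1)(c1ccccc1)c1ccccc1 | intermediate
17 | 5-bromo-1,2-dimethoxy-3-[(1S)-1,5,5-trimethylcyclopent-2-en-1-yl]benzene | CC1(C)CC=C[C@]1(C)c1cc(Br)cc(OC)c1OC | intermediate
18 | (E)-1,2-bis(4,4,5,5-tetramethyl-1,3,2-dioxaborolan-2-yl)ethene | CC1(C)OB(/C=C/B2OC(C)(C)C(C)(C)O2)OC1(C)C | starting material
19 | 2-[(E)-2-{3,4-dimethoxy-5-[(1S)-1,5,5-trimethylcyclopent-2-en-1-yl]phenyl}ethenyl]-4,4,5,5-tetramethyl-1,3,2-dioxaborolane, not isolated | CC1(C)OB(/C=C/c2cc(OC)c(OC)c([C@@]3(C)C=CCC3(C)C)c2)OC1(C)C | intermediate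
20 | (E)-1,2-bis{3,4-dimethoxy-5-[(1S)-1,5,5-trimethylcyclopent-2-en-1-yl]phenyl}ethene | COc1cc(/C=C/c2cc(OC)c(OC)c([C@@]3(C)C=CCC3(C)C)c2)cc([C@@]2(C)C=CCC2(C)C)c1OC | intermediate
21 | 1,2-bis{3,4-dimethoxy-5-[(1S)-1,2,2-trimethylcyclopentyl]phenyl}ethane | COc1cc(CCc2cc(OC)c(OC)c([C@@]3(C)CCCC3(C)C)c2)cc([C@@]2(C)CCCC2(C)C)c1OC | intermediate
22 | 1,2-bis{2-bromo-7-[(1S)-1,2,2-trimethylcyclopentyl]-1,3,2-benzodioxaborol-5-yl}ethane, not isolated | BrB1Oc2cc(CCc3cc4OB(Br)Oc4c([C@@]5(C)CCCC5(C)C)c3)cc([C@@]3(C)CCCC3(C)C)c2O1 | intermediate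
23 | 5,5'-(ethane-1,2-diyl)bis{3-[(1S)-1,2,2-trimethylcyclopentyl]benzene-1,2-diol} (CNP0144189.1) | CC1(C)CCC[C@]1(C)c1cc(CCc2cc(O)c(O)c([C@@]3(C)CCCC3(C)C)c2)cc(O)c1O | target

Total step count: 12. Longest linear sequence: 12 steps (1 to 23; the second copy of 17 and linchpin 18 enter at step 10).

**Steps most likely to fail**

Step 9 (proposed new method). The tertiary radical may undergo a 1,2-formyl or 1,2-aryl shift before it is trapped, the ylide may be protonated before it closes, or the hydroxy lactone may open too slowly. The fallback uses known homologation and metathesis chemistry, sets out from acid 12 and returns at 17. Reduction with LiAlH4 (THF, 0 °C) should give (3S,4E)-3-(5-bromo-2,3-dimethoxyphenyl)-2,2,3-trimethylhex-4-en-1-ol F1. Dess–Martin oxidation should give (3R,4E)-3-(5-bromo-2,3-dimethoxyphenyl)-2,2,3-trimethylhex-4-enal F2. Wittig reaction with Ph3P=CHOMe should give (4S,5E)-4-(5-bromo-2,3-dimethoxyphenyl)-1-methoxy-3,3,4-trimethylhepta-1,5-diene F3 (enol ether as an E/Z mixture). Hydrolysis with aqueous HCl in THF should give (4S,5E)-4-(5-bromo-2,3-dimethoxyphenyl)-3,3,4-trimethylhept-5-enal F4. Methylenation with Ph3P=CH2 should give (5S,6E)-5-(5-bromo-2,3-dimethoxyphenyl)-4,4,5-trimethylocta-1,6-diene F5. Ring-closing metathesis with the second-generation Grubbs catalyst RuCl2(=CHPh)(H2IMes)(PCy3) (CH2Cl2, 40 °C, loss of propene) should then close the same cyclopentene 17.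

Step 7. Enolisation and rearrangement at the congested site may be slow, the allylic carboxylate may eliminate, or leakage through a boat transition state may erode the chirality transfer while two adjacent quaternary carbons are formed at once. The fallback makes only one quaternary carbon in the sigmatropic step, sets out from alcohol 8 and returns at 12. Johnson–Claisen rearrangement of 8 with trimethyl orthopropionate (cat. propanoic acid, xylene, 140 °C; same chair transfer) should give methyl (2RS,3S,4E)-3-(5-bromo-2,3-dimethoxyphenyl)-2,3-dimethylhex-4-enoate F6. Enolate methylation (LiN(iPr)2, THF, −78 °C; MeI) should give methyl (3R,4E)-3-(5-bromo-2,3-dimethoxyphenyl)-2,2,3-trimethylhex-4-enoate F7. O-Methyl cleavage of this hindered ester with LiI in pyridine at reflux, then acidification, should give acid 12.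

Step 10. The alkenylboronate may protodeboronate after the first coupling, or the reaction may stall at the mono-coupled stage, so that the bridge is not completed. The fallback builds the bridge by carbonyl reductive coupling, sets out from 17 and returns at 20. Bromine–lithium exchange (n-BuLi, THF, −78 °C) and formylation with DMF should give 3,4-dimethoxy-5-[(1S)-1,5,5-trimethylcyclopent-2-en-1-yl]benzaldehyde F8. McMurry coupling (TiCl4, Zn, pyridine, THF, reflux) should give stilbene 20; any Z isomer is of no consequence because step 11 saturates the bridge.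

**Further compounds**

F1 | step 9 | (3S,4E)-3-(5-bromo-2,3-dimethoxyphenyl)-2,2,3-trimethylhex-4-en-1-ol | OCC(C)(C)[C@@](C)(c1cc(Br)cc(OC)c1OC)/C=C/C
F2 | step 9 | (3R,4E)-3-(5-bromo-2,3-dimethoxyphenyl)-2,2,3-trimethylhex-4-enal | O=CC(C)(C)[C@@](C)(c1cc(Br)cc(OC)c1OC)/C=C/C
F3 | step 9 | (4S,5E)-4-(5-bromo-2,3-dimethoxyphenyl)-1-methoxy-3,3,4-trimethylhepta-1,5-diene | COC=CC(C)(C)[C@@](C)(c1cc(Br)cc(OC)c1OC)/C=C/C
F4 | step 9 | (4S,5E)-4-(5-bromo-2,3-dimethoxyphenyl)-3,3,4-trimethylhept-5-enal | O=CCC(C)(C)[C@@](C)(c1cc(Br)cc(OC)c1OC)/C=C/C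
F5 | step 9 | (5S,6E)-5-(5-bromo-2,3-dimethoxyphenyl)-4,4,5-trimethylocta-1,6-diene | C=CCC(C)(C)[C@@](C)(c1cc(Br)cc(OC)c1OC)/C=C/C
F6 | step 7 | methyl (2RS,3S,4E)-3-(5-bromo-2,3-dimethoxyphenyl)-2,3-dimethylhex-4-enoate | COC(=O)C(C)[C@@](C)(c1cc(Br)cc(OC)c1OC)/C=C/C
F7 | step 7 | methyl (3R,4E)-3-(5-bromo-2,3-dimethoxyphenyl)-2,2,3-trimethylhex-4-enoate | COC(=O)C(C)(C)[C@@](C)(c1cc(Br)cc(OC)c1OC)/C=C/C
F8 | step 10 | 3,4-dimethoxy-5-[(1S)-1,5,5-trimethylcyclopent-2-en-1-yl]benzaldehyde | COc1cc(C=O)cc([C@@]2(C)C=CCC2(C)C)c1OC
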